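## Retrosynthetic overview

1. Last disconnection: the C(sp)–C(sp2) bond between the ethynyl carbon of the cyclohexenyl alkyne 7 and the methyl-bearing alkene carbon, made by palladium-catalysed hydroalkynylation of the terminal allene of polyene 34.
2. 34 comes from vinyl bromide 32 by Stille allenylation; the (Z)-ylidenebutenolide comes from butenolide 24 and bromotrienal 28 by vinylogous aldol condensation.
3. Butenolide 24 is unmasked from 2-silylfuran 20 (singlet oxygen, then NaBH4); the dihydrofuran in 20 is closed from α-hydroxyallene 19 by silver-catalysed cyclisation with axis-to-centre transfer; 19 comes from ethynyl oxirane 12 by syn SN2′ opening with a furyl Grignard reagent.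
4. Both six-membered rings come from (4R,6R)-actinol through one enol triflate 4. Ring order: carbocycles (bought) → oxirane (temporary) → dihydrofuran → butenolide (from a temporary furan); the key step closes no ring.
5. Enabling feature: the alkene carbon bonded to the alkyne carries a CH3 and is double-bonded to a CH, so C≡C–C(CH3)=CH is the formal adduct of the ethynyl C–H across the terminal C=C of a CH2=C=CH– allene. That allene is conjugated through the triene to the ylidenebutenolide carbonyl, and the cyclohexene ring flanks the alkyne with a C-methyl and a gem-dimethyl carbon, which makes it a poor acceptor.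

Key step: step 20

Remark: (4R,6R)-actinol, potassium glutaconaldehyde enolate, 3-bromofuran, 2-(triphenylphosphoranylidene)propanal and tributyl(propa-1,2-dienyl)stannane are taken as purchasable; the allene axis in the SMILES of 18 and 19 is written in the extended-tetrahedral convention.

## Route

Step 1
Reactants: 1 (4R,6R)-4-hydroxy-2,2,6-trimethylcyclohexan-1-one (actinol)
Product: 2 (4R,6R)-4-[(tert-butyldimethylsilyl)oxy]-2,2,6-trimethylcyclohexan-1-one
Conditions: TBSCl, imidazole, DMF, 25 °C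
Reagents that add atoms: tert-butyl(chloro)dimethylsilane, CC(C)(C)[Si](C)(C)Cl
Why: Imidazole-promoted silylation of the secondary alcohol is routine, leaves both stereocentres untouched and protects the hydroxyl through the enolate, organometallic and oxidation steps.

Step 2
Reactants: 2 (4R,6R)-4-[(tert-butyldimethylsilyl)oxy]-2,2,6-trimethylcyclohexan-1-one
Product: 4 (4R)-4-[(tert-butyldimethylsilyl)oxy]-2,6,6-trimethylcyclohex-1-en-1-yl trifluoromethanesulfonate, via lithium enolate 3 (not isolated)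
Conditions: LiN(iPr)2, THF, −78 → 0 °C; then PhNTf2, 0 → 25 °C
Reagents that add atoms: N-phenylbis(trifluoromethanesulfonimide), O=S(=O)(N(c1ccccc1)S(=O)(=O)C(F)(F)F)C(F)(F)F
Why: The ketone has a single enolisable position, so enol triflate formation gives one regioisomer; the C6 stereocentre is erased on purpose and the carbinol centre is unaffected.

Step 3
Reactants: 4 (4R)-4-[(tert-butyldimethylsilyl)oxy]-2,6,6-trimethylcyclohex-1-en-1-yl trifluoromethanesulfonate; 5 ethynyl(trimethyl)silane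
Product: 6 tert-butyl(dimethyl){[(1R)-3,5,5-trimethyl-4-[(trimethylsilyl)ethynyl]cyclohex-3-en-1-yl]oxy}silane
Conditions: Pd(PPh3)4 (5 mol %), CuI (10 mol %), Et3N, DMF, 25 → 50 °C
Reagents that add atoms: none
Why: Sonogashira coupling of the vinyl triflate with the silyl-capped alkyne installs the two alkyne carbons at the hindered ring carbon under zerovalent-palladium and copper iodide catalysis, with no stereocentre involved.

Step 4
Reactants: 6 tert-butyl(dimethyl){[(1R)-3,5,5-trimethyl-4-[(trimethylsilyl)ethynyl]cyclohex-3-en-1-yl]oxy}silane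
Product: 7 (1R)-4-ethynyl-3,5,5-trimethylcyclohex-3-en-1-ol
Conditions: TBAF, THF, 0 → 25 °C
Reagents that add atoms: none
Why: Fluoride cleaves the alkynyl C–Si bond and the O–Si bond in one operation, giving the free hydroxy alkyne that is the donor in the last step without touching the carbinol configuration.

Step 5
Reactants: 4 (4R)-4-[(tert-butyldimethylsilyl)oxy]-2,6,6-trimethylcyclohex-1-en-1-yl trifluoromethanesulfonate
Product: 8 methyl (4R)-4-[(tert-butyldimethylsilyl)oxy]-2,6,6-trimethylcyclohex-1-ene-1-carboxylate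
Conditions: Pd(OAc)2 (cat.), PPh3, CO (1 atm), MeOH, Et3N, DMF, 60 °C
Reagents that add atoms: carbon monoxide, [C-]#[O+]; methanol, CO
Why: Palladium-catalysed methoxycarbonylation of the vinyl triflate (oxidative addition, CO insertion, methanolysis) attaches the one-carbon handle needed for a directed epoxidation.

Step 6
Reactants: 8 methyl (4R)-4-[(tert-butyldimethylsilyl)oxy]-2,6,6-trimethylcyclohex-1-ene-1-carboxylate
Product: 9 [(4R)-4-[(tert-butyldimethylsilyl)oxy]-2,6,6-trimethylcyclohex-1-en-1-yl]methanol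
Conditions: i-Bu2AlH, CH2Cl2, −78 → 0 °C
Reagents that add atoms: none
Why: Diisobutylaluminium hydride reduces the hindered conjugated ester by 1,2-addition to the primary allylic alcohol, the directing group for the next step.

Step 7
Reactants: 9 [(4R)-4-[(tert-butyldimethylsilyl)oxy]-2,6,6-trimethylcyclohex-1-en-1-yl]methanol
Product: 10 [(1R,4S,6R)-4-[(tert-butyldimethylsilyl)oxy]-2,2,6-trimethyl-7-oxabicyclo[4.1.0]heptan-1-yl]methanol
Conditions: Ti(OiPr)4, D-(−)-diethyl tartrate, t-BuOOH, 4 Å molecular sieves, CH2Cl2, −20 °C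
Reagents that add atoms: tert-butyl hydroperoxide, CC(C)(C)OO
Why: Sharpless asymmetric epoxidation of the primary allylic alcohol is reagent-controlled; the titanium complex of D-(−)-diethyl tartrate should deliver oxygen to the ring face anti to the silyloxy group, setting both oxirane carbons (1R and 6R).

Step 8
Reactants: 10 [(1R,4S,6R)-4-[(tert-butyldimethylsilyl)oxy]-2,2,6-trimethyl-7-oxabicyclo[4.1.0]heptan-1-yl]methanol
Product: 11 (1S,4S,6R)-4-[(tert-butyldimethylsilyl)oxy]-2,2,6-trimethyl-7-oxabicyclo[4.1.0]heptane-1-carbaldehyde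
Conditions: Dess–Martin periodinane, pyridine, CH2Cl2, 0 → 25 °C
Reagents that add atoms: none
Why: Dess–Martin oxidation gives the aldehyde under nearly neutral conditions that spare the oxirane and silyl ether, and the fully substituted alpha carbon cannot epimerise (the descriptor changes only through CIP priorities).

Step 9
Reactants: 11 (1S,4S,6R)-4-[(tert-butyldimethylsilyl)oxy]-2,2,6-trimethyl-7-oxabicyclo[4.1.0]heptane-1-carbaldehyde
Product: 12 (1R,4S,6R)-4-[(tert-butyldimethylsilyl)oxy]-1-ethynyl-2,2,6-trimethyl-7-oxabicyclo[4.1.0]heptane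
Conditions: dimethyl (1-diazo-2-oxopropyl)phosphonate, K2CO3, MeOH, 0 → 25 °C
Reagents that add atoms: dimethyl (1-diazo-2-oxopropyl)phosphonate, CC(=O)C(=[N+]=[N-])P(=O)(OC)OC
Why: Seyferth–Gilbert homologation in the Ohira–Bestmann variant converts the non-enolisable aldehyde into the terminal alkyne through the alkylidene carbene 1,2-hydrogen shift, leaving the oxirane stereocentres unchanged.

Step 10
Reactants: 13 3-bromofuran
Product: 15 (3-bromofuran-2-yl)trimethylsilane, via 3-bromo-2-furyllithium 14 (not isolated)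
Conditions: LiN(iPr)2, THF, −78 °C; then Me3SiCl, −78 → 25 °C
Reagents that add atoms: chlorotrimethylsilane, C[Si](C)(C)Cl
Why: The bromine acidifies the adjacent C2–H, so the amide base deprotonates there without halogen–metal exchange, and silylation places the group that later dictates the regiochemistry of the furan oxidation.

Step 11
Reactants: 15 (3-bromofuran-2-yl)trimethylsilane; 12 (1R,4S,6R)-4-[(tert-butyldimethylsilyl)oxy]-1-ethynyl-2,2,6-trimethyl-7-oxabicyclo[4.1.0]heptane
Product: 19 (1R,5S)-5-[(tert-butyldimethylsilyl)oxy]-1,3,3-trimethyl-2-{(aS)-2-[2-(trimethylsilyl)furan-3-yl]ethenylidene}cyclohexan-1-ol, via 2-silyl-3-furyllithium 16 (not isolated), via furylmagnesium chloride 17 (not isolated), via allenyl trimethylsilyl ether 18 (not isolated)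
Conditions: 15, n-BuLi, Et2O, −78 °C; MgCl2, −78 → −40 °C; then CuBr (5 mol %), Me3SiCl, 12, Et2O–pentane, −50 → −20 °C; K2CO3, MeOH work-up
Reagents that add atoms: none
Why: Copper-catalysed SN2′ opening of a propargylic oxirane by a Grignard reagent in the chloride and chlorotrimethylsilane regime runs by syn carbocupration and syn beta-elimination, so the furyl group should enter on the face from which the oxirane oxygen departs, giving the (aS) axis with the tertiary carbinol unchanged; an anti opening would lead to the C2 epimer of 20.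

Step 12
Reactants: 19 (1R,5S)-5-[(tert-butyldimethylsilyl)oxy]-1,3,3-trimethyl-2-{(aS)-2-[2-(trimethylsilyl)furan-3-yl]ethenylidene}cyclohexan-1-ol
Product: 20 tert-butyl(dimethyl){[(2R,6S,7aR)-4,4,7a-trimethyl-2-[2-(trimethylsilyl)furan-3-yl]-2,4,5,6,7,7a-hexahydro-1-benzofuran-6-yl]oxy}silane
Conditions: AgNO3 (20 mol %), CaCO3, acetone–H2O (4:1), 25 °C, dark
Reagents that add atoms: none
Why: Silver-catalysed 5-endo-trig cycloisomerisation of the alpha-hydroxyallene (anti oxymetalation, then protodemetalation) closes the 2,5-dihydrofuran with axis-to-centre chirality transfer; the (aS) axis places the furyl group trans to the angular methyl, giving 2R.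

Step 13
Reactants: 20 tert-butyl(dimethyl){[(2R,6S,7aR)-4,4,7a-trimethyl-2-[2-(trimethylsilyl)furan-3-yl]-2,4,5,6,7,7a-hexahydro-1-benzofuran-6-yl]oxy}silane
Product: 22 3-[(2R,6S,7aR)-6-[(tert-butyldimethylsilyl)oxy]-4,4,7a-trimethyl-2,4,5,6,7,7a-hexahydro-1-benzofuran-2-yl]-5-hydroxyfuran-2(5H)-one (both C5 epimers), via silyl oxobutenoate 21 (not isolated)
Conditions: O2, hν (visible light), tetraphenylporphyrin (cat.), CH2Cl2, −78 °C; then H2O, 0 °C
Reagents that add atoms: dioxygen, O=O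
Why: The furan reacts with singlet oxygen far faster than the trisubstituted alkene, and in the [4+2] endoperoxide the silyl group migrates from carbon to oxygen, so the silicon-bearing carbon becomes the lactone carbonyl next to the dihydrofuranyl substituent.

Step 14
Reactants: 22 3-[(2R,6S,7aR)-6-[(tert-butyldimethylsilyl)oxy]-4,4,7a-trimethyl-2,4,5,6,7,7a-hexahydro-1-benzofuran-2-yl]-5-hydroxyfuran-2(5H)-one
Product: 24 3-[(2R,6S,7aR)-6-[(tert-butyldimethylsilyl)oxy]-4,4,7a-trimethyl-2,4,5,6,7,7a-hexahydro-1-benzofuran-2-yl]furan-2(5H)-one, via sodium hydroxybutenoate 23 (not isolated)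
Conditions: NaBH4, THF–MeOH, 0 °C; then 1 M HCl to pH 3, 25 °C
Reagents that add atoms: none
Why: Borohydride reduces the aldehyde of the ring-opened formyl acrylate form and brief acidification lactonises the (Z)-hydroxy acid, giving the butenolide without touching the allylic ether stereocentre.

Step 15
Reactants: 25 potassium (1E,3E)-5-oxopenta-1,3-dien-1-olate
Product: 26 (2E,4E)-5-bromopenta-2,4-dienal
Conditions: PPh3, Br2, CH2Cl2, 0 °C; then 25, 0 → 25 °C
Reagents that add atoms: bromine, BrBr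
Why: Dibromotriphenylphosphorane converts the vinylogous carboxylate into the vinylogous acyl bromide by O-phosphonium formation and addition–elimination of bromide, the product settling as the (2E,4E) isomer.

Step 16
Reactants: 26 (2E,4E)-5-bromopenta-2,4-dienal; 27 2-(triphenyl-λ5-phosphanylidene)propanal
Product: 28 (2E,4E,6E)-7-bromo-2-methylhepta-2,4,6-trienal
Conditions: toluene, 40 °C, dark
Reagents that add atoms: none
Why: Wittig olefination with the formyl-stabilised ylide is (E)-selective and adds the methyl-bearing C3 unit, the more hindered alpha-methyl enal product reacting more slowly than the starting aldehyde.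

Step 17
Reactants: 24 3-[(2R,6S,7aR)-6-[(tert-butyldimethylsilyl)oxy]-4,4,7a-trimethyl-2,4,5,6,7,7a-hexahydro-1-benzofuran-2-yl]furan-2(5H)-one; 28 (2E,4E,6E)-7-bromo-2-methylhepta-2,4,6-trienal
Product: 31 (5Z)-5-[(2E,4E,6E)-7-bromo-2-methylhepta-2,4,6-trien-1-ylidene]-3-[(2R,6S,7aR)-6-[(tert-butyldimethylsilyl)oxy]-4,4,7a-trimethyl-2,4,5,6,7,7a-hexahydro-1-benzofuran-2-yl]furan-2(5H)-one, via silyloxyfuran 29 (not isolated), via aldol silyl ether 30 (not isolated)
Conditions: TBSOTf, i-Pr2NEt, CH2Cl2, −78 → 0 °C; then DBU, 25 °C, dark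
Reagents that add atoms: none
Why: One-pot vinylogous Mukaiyama aldol addition of the in situ 2-silyloxyfuran to the enal at furan C5, followed by amidine-induced E1cB loss of silanol, gives the ylidenebutenolide; the (Z) geometry is thermodynamically preferred because the methyl-bearing chain avoids the ring C4–H.

Step 18
Reactants: 31 (5Z)-5-[(2E,4E,6E)-7-bromo-2-methylhepta-2,4,6-trien-1-ylidene]-3-[(2R,6S,7aR)-6-[(tert-butyldimethylsilyl)oxy]-4,4,7a-trimethyl-2,4,5,6,7,7a-hexahydro-1-benzofuran-2-yl]furan-2(5H)-one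
Product: 32 (5Z)-5-[(2E,4E,6E)-7-bromo-2-methylhepta-2,4,6-trien-1-ylidene]-3-[(2R,6S,7aR)-6-hydroxy-4,4,7a-trimethyl-2,4,5,6,7,7a-hexahydro-1-benzofuran-2-yl]furan-2(5H)-one
Conditions: HF·pyridine, pyridine, THF, 0 → 25 °C
Reagents that add atoms: none
Why: Buffered hydrogen fluoride–pyridine removes the secondary silyl ether without base damage to the ylidenebutenolide and is too weakly acidic to ionise the dihydrofuran ether carbon, which the lactone deactivates.

Step 19
Reactants: 32 (5Z)-5-[(2E,4E,6E)-7-bromo-2-methylhepta-2,4,6-trien-1-ylidene]-3-[(2R,6S,7aR)-6-hydroxy-4,4,7a-trimethyl-2,4,5,6,7,7a-hexahydro-1-benzofuran-2-yl]furan-2(5H)-one; 33 tributyl(propa-1,2-dien-1-yl)stannane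
Product: 34 (5Z)-3-[(2R,6S,7aR)-6-hydroxy-4,4,7a-trimethyl-2,4,5,6,7,7a-hexahydro-1-benzofuran-2-yl]-5-[(2E,4E,6E)-2-methyldeca-2,4,6,8,9-pentaen-1-ylidene]furan-2(5H)-one
Conditions: Pd2(dba)3 (2.5 mol %), AsPh3 (20 mol %), LiCl, NMP, 25 °C, dark
Reagents that add atoms: none
Why: Stille coupling of the terminal vinyl bromide with the allenylstannane transfers the allenyl group with retention of the (E) alkene geometry under neutral conditions, installing the cumulated terminus one step before it is used.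

Step 20
Reactants: 34 (5Z)-3-[(2R,6S,7aR)-6-hydroxy-4,4,7a-trimethyl-2,4,5,6,7,7a-hexahydro-1-benzofuran-2-yl]-5-[(2E,4E,6E)-2-methyldeca-2,4,6,8,9-pentaen-1-ylidene]furan-2(5H)-one; 7 (1R)-4-ethynyl-3,5,5-trimethylcyclohex-3-en-1-ol
Product: 35 (5Z)-3-[(2R,6S,7aR)-6-hydroxy-4,4,7a-trimethyl-2,4,5,6,7,7a-hexahydro-1-benzofuran-2-yl]-5-[(2E,4E,6E,8E)-11-[(4R)-4-hydroxy-2,6,6-trimethylcyclohex-1-en-1-yl]-2,9-dimethylundeca-2,4,6,8-tetraen-10-yn-1-ylidene]furan-2(5H)-one (target)
Conditions: Pd(OAc)2 (5 mol %), P(2,6-(MeO)2C6H3)3 (5 mol %), 7 (1.5 equiv), benzene–THF, 25 °C, dark, argon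
Reagents that add atoms: none
Why: Proposed new method: Pd(OAc)2 and the bulky electron-rich triarylphosphane should convert alkyne 7 into an alkynylpalladium hydride or acetate that adds across the terminal C=C of the allene in 34 (H to the CH2 terminus, palladium to the central carbon), and C(sp)–C(sp2) reductive elimination then gives the enyne, so one redox-neutral operation creates the fragment-joining bond, the C-methyl group (from the allene CH2) and the (E)-trisubstituted alkene with nothing set free. The closest known reaction type is the palladium-catalysed cross-addition of terminal alkynes to allenes and to 2-alkynoates, which gives (E)-3-methyl-2-en-4-ynoates; its use on an allene conjugated to a polyene (a vinylogous allenoate) is the new element. No ring is closed and no stereocentre is formed; the only new stereoelement is the alkene geometry, set kinetically because the metal approaches the terminal double bond from the side of the hydrogen on the distal CH(polyenyl) carbon, so the alkynyl group ends trans to the chain (E), an isomer that equilibrating methods would not favour. The step needs regioselectivity (alkynyl to the central allene carbon), which conjugation through to the lactone carbonyl and the preference for the fully conjugated product should secure, and chemoselectivity for the allene over the internal polyene and over self-dimerisation of 7, which the higher reactivity of the cumulated terminal double bond and the C-methyl and gem-dimethyl carbons flanking the alkyne should secure. Both free hydroxyl groups and the (Z)-ylidenebutenolide should be inert under these neutral conditions at 25 °C in the dark.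

## Compound list

1 | (4R,6R)-4-hydroxy-2,2,6-trimethylcyclohexan-1-one | C[C@H]1C(=O)C(C)(C)C[C@H](O)C1 | starting material
2 | (4R,6R)-4-[(tert-butyldimethylsilyl)oxy]-2,2,6-trimethylcyclohexan-1-one | C[C@H]1C(=O)C(C)(C)C[C@H](O[Si](C)(C)C(C)(C)C)C1 | intermediate
3 | lithium (4R)-4-[(tert-butyldimethylsilyl)oxy]-2,6,6-trimethylcyclohex-1-en-1-olate | [Li+].CC1=C([O-])C(C)(C)C[C@H](O[Si](C)(C)C(C)(C)C)C1 | intermediate
4 | (4R)-4-[(tert-butyldimethylsilyl)oxy]-2,6,6-trimethylcyclohex-1-en-1-yl trifluoromethanesulfonate | CC1=C(OS(=O)(=O)C(F)(F)F)C(C)(C)C[C@H](O[Si](C)(C)C(C)(C)C)C1 | intermediate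
5 | ethynyl(trimethyl)silane | C#C[Si](C)(C)C | starting material
6 | tert-butyl(dimethyl){[(1R)-3,5,5-trimethyl-4-[(trimethylsilyl)ethynyl]cyclohex-3-en-1-yl]oxy}silane | CC1=C(C#C[Si](C)(C)C)C(C)(C)C[C@H](O[Si](C)(C)C(C)(C)C)C1 | intermediate
7 | (1R)-4-ethynyl-3,5,5-trimethylcyclohex-3-en-1-ol | CC1=C(C#C)C(C)(C)C[C@H](O)C1 | intermediate
8 | methyl (4R)-4-[(tert-butyldimethylsilyl)oxy]-2,6,6-trimethylcyclohex-1-ene-1-carboxylate | CC1=C(C(=O)OC)C(C)(C)C[C@H](O[Si](C)(C)C(C)(C)C)C1 | intermediate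
9 | [(4R)-4-[(tert-butyldimethylsilyl)oxy]-2,6,6-trimethylcyclohex-1-en-1-yl]methanol | CC1=C(CO)C(C)(C)C[C@H](O[Si](C)(C)C(C)(C)C)C1 | intermediate
10 | [(1R,4S,6R)-4-[(tert-butyldimethylsilyl)oxy]-2,2,6-trimethyl-7-oxabicyclo[4.1.0]heptan-1-yl]methanol | C[C@]12O[C@@]1(CO)C(C)(C)C[C@H](O[Si](C)(C)C(C)(C)C)C2 | intermediate
11 | (1S,4S,6R)-4-[(tert-butyldimethylsilyl)oxy]-2,2,6-trimethyl-7-oxabicyclo[4.1.0]heptane-1-carbaldehyde | C[C@]12O[C@@]1(C=O)C(C)(C)C[C@H](O[Si](C)(C)C(C)(C)C)C2 | intermediate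
12 | (1R,4S,6R)-4-[(tert-butyldimethylsilyl)oxy]-1-ethynyl-2,2,6-trimethyl-7-oxabicyclo[4.1.0]heptane | C[C@]12O[C@@]1(C#C)C(C)(C)C[C@H](O[Si](C)(C)C(C)(C)C)C2 | intermediate
13 | 3-bromofuran | Brc1ccoc1 | starting material
14 | (3-bromofuran-2-yl)lithium | [Li]c1occc1Br | intermediate
15 | (3-bromofuran-2-yl)trimethylsilane | C[Si](C)(C)c1occc1Br | intermediate
16 | [2-(trimethylsilyl)furan-3-yl]lithium | [Li]c1ccoc1[Si](C)(C)C | intermediate
17 | chloro[2-(trimethylsilyl)furan-3-yl]magnesium | Cl[Mg]c1ccoc1[Si](C)(C)C | intermediate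
18 | O-trimethylsilyl ether of 19 (same (aS) axis) | C[C@@]1(O[Si](C)(C)C)C[C@@H](O[Si](C)(C)C(C)(C)C)CC(C)(C)C1=[C@]=C([H])c1ccoc1[Si](C)(C)C | intermediate
19 | (1R,5S)-5-[(tert-butyldimethylsilyl)oxy]-1,3,3-trimethyl-2-{(aS)-2-[2-(trimethylsilyl)furan-3-yl]ethenylidene}cyclohexan-1-ol | C[C@@]1(O)C[C@@H](O[Si](C)(C)C(C)(C)C)CC(C)(C)C1=[C@]=C([H])c1ccoc1[Si](C)(C)C | intermediate
20 | tert-butyl(dimethyl){[(2R,6S,7aR)-4,4,7a-trimethyl-2-[2-(trimethylsilyl)furan-3-yl]-2,4,5,6,7,7a-hexahydro-1-benzofuran-6-yl]oxy}silane | C[Si](C)(C)c1occc1[C@H]1C=C2C(C)(C)C[C@H](O[Si](C)(C)C(C)(C)C)C[C@@]2(C)O1 | intermediate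
21 | trimethylsilyl (2Z)-2-[(2R,6S,7aR)-6-[(tert-butyldimethylsilyl)oxy]-4,4,7a-trimethyl-2,4,5,6,7,7a-hexahydro-1-benzofuran-2-yl]-4-oxobut-2-enoate | O=C/C=C(\C(=O)O[Si](C)(C)C)[C@H]1C=C2C(C)(C)C[C@H](O[Si](C)(C)C(C)(C)C)C[C@@]2(C)O1 | intermediate
22 | 3-[(2R,6S,7aR)-6-[(tert-butyldimethylsilyl)oxy]-4,4,7a-trimethyl-2,4,5,6,7,7a-hexahydro-1-benzofuran-2-yl]-5-hydroxyfuran-2(5H)-one (both C5 epimers) | O=C1OC(O)C=C1[C@H]1C=C2C(C)(C)C[C@H](O[Si](C)(C)C(C)(C)C)C[C@@]2(C)O1 | intermediate
23 | sodium (2Z)-2-[(2R,6S,7aR)-6-[(tert-butyldimethylsilyl)oxy]-4,4,7a-trimethyl-2,4,5,6,7,7a-hexahydro-1-benzofuran-2-yl]-4-hydroxybut-2-enoate | [Na+].[O-]C(=O)/C(=C\CO)[C@H]1C=C2C(C)(C)C[C@H](O[Si](C)(C)C(C)(C)C)C[C@@]2(C)O1 | intermediate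
24 | 3-[(2R,6S,7aR)-6-[(tert-butyldimethylsilyl)oxy]-4,4,7a-trimethyl-2,4,5,6,7,7a-hexahydro-1-benzofuran-2-yl]furan-2(5H)-one | O=C1OCC=C1[C@H]1C=C2C(C)(C)C[C@H](O[Si](C)(C)C(C)(C)C)C[C@@]2(C)O1 | intermediate
25 | potassium (1E,3E)-5-oxopenta-1,3-dien-1-olate | [K+].[O-]/C=C/C=C/C=O | starting material
26 | (2E,4E)-5-bromopenta-2,4-dienal | Br/C=C/C=C/C=O | intermediate
27 | 2-(triphenyl-λ5-phosphanylidene)propanal | CC(C=O)=P(c1ccccc1)(c1ccccc1)c1ccccc1 | starting material
28 | (2E,4E,6E)-7-bromo-2-methylhepta-2,4,6-trienal | Br/C=C/C=C/C=C(C)/C=O | intermediate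
29 | tert-butyl(dimethyl){[3-[(2R,6S,7aR)-6-[(tert-butyldimethylsilyl)oxy]-4,4,7a-trimethyl-2,4,5,6,7,7a-hexahydro-1-benzofuran-2-yl]furan-2-yl]oxy}silane | CC(C)(C)[Si](C)(C)Oc1occc1[C@H]1C=C2C(C)(C)C[C@H](O[Si](C)(C)C(C)(C)C)C[C@@]2(C)O1 | intermediate
30 | 5-[(2E,4E,6E)-7-bromo-1-[(tert-butyldimethylsilyl)oxy]-2-methylhepta-2,4,6-trien-1-yl]-3-[(2R,6S,7aR)-6-[(tert-butyldimethylsilyl)oxy]-4,4,7a-trimethyl-2,4,5,6,7,7a-hexahydro-1-benzofuran-2-yl]furan-2(5H)-one (diastereomers at the two new centres) | Br/C=C/C=C/C=C(C)/C(O[Si](C)(C)C(C)(C)C)C1OC(=O)C([C@H]2C=C3C(C)(C)C[C@H](O[Si](C)(C)C(C)(C)C)C[C@@]3(C)O2)=C1 | intermediate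
31 | (5Z)-5-[(2E,4E,6E)-7-bromo-2-methylhepta-2,4,6-trien-1-ylidene]-3-[(2R,6S,7aR)-6-[(tert-butyldimethylsilyl)oxy]-4,4,7a-trimethyl-2,4,5,6,7,7a-hexahydro-1-benzofuran-2-yl]furan-2(5H)-one | Br/C=C/C=C/C=C(C)/C=C1/C=C([C@H]2C=C3C(C)(C)C[C@H](O[Si](C)(C)C(C)(C)C)C[C@@]3(C)O2)C(=O)O1 | intermediate
32 | (5Z)-5-[(2E,4E,6E)-7-bromo-2-methylhepta-2,4,6-trien-1-ylidene]-3-[(2R,6S,7aR)-6-hydroxy-4,4,7a-trimethyl-2,4,5,6,7,7a-hexahydro-1-benzofuran-2-yl]furan-2(5H)-one | Br/C=C/C=C/C=C(C)/C=C1/C=C([C@H]2C=C3C(C)(C)C[C@H](O)C[C@@]3(C)O2)C(=O)O1 | intermediate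
33 | tributyl(propa-1,2-dien-1-yl)stannane | C=C=C[Sn](CCCC)(CCCC)CCCC | starting material
34 | (5Z)-3-[(2R,6S,7aR)-6-hydroxy-4,4,7a-trimethyl-2,4,5,6,7,7a-hexahydro-1-benzofuran-2-yl]-5-[(2E,4E,6E)-2-methyldeca-2,4,6,8,9-pentaen-1-ylidene]furan-2(5H)-one | C=C=C/C=C/C=C/C=C(C)/C=C1/C=C([C@H]2C=C3C(C)(C)C[C@H](O)C[C@@]3(C)O2)C(=O)O1 | intermediate
35 | (5Z)-3-[(2R,6S,7aR)-6-hydroxy-4,4,7a-trimethyl-2,4,5,6,7,7a-hexahydro-1-benzofuran-2-yl]-5-[(2E,4E,6E,8E)-11-[(4R)-4-hydroxy-2,6,6-trimethylcyclohex-1-en-1-yl]-2,9-dimethylundeca-2,4,6,8-tetraen-10-yn-1-ylidene]furan-2(5H)-one | CC1=C(C#C/C(C)=C/C=C/C=C/C=C(C)/C=C2/C=C([C@H]3C=C4C(C)(C)C[C@H](O)C[C@@]4(C)O3)C(=O)O2)C(C)(C)C[C@H](O)C1 | target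

## Step count and risks

Total step count: 20. Longest linear sequence: 15 steps (steps 1, 2, 5–9, 11–14, 17–20).

Steps most likely to fail:

1. Step 20 (bears the label). The allene insertion may lose regiocontrol, the vinylallene may oligomerise on palladium, or the donor alkyne may add to itself faster than to the allene. The fallback sets out from 31 and 7 and comes back at 35 using known couplings. Stille coupling of 31 with tributyl(prop-1-yn-1-yl)stannane (Pd2(dba)3, AsPh3, NMP, 25 °C) would give the propynyl polyene (5Z)-3-[(2R,6S,7aR)-6-[(tert-butyldimethylsilyl)oxy]-4,4,7a-trimethyl-2,4,5,6,7,7a-hexahydro-1-benzofuran-2-yl]-5-[(2E,4E,6E)-2-methyldeca-2,4,6-trien-8-yn-1-ylidene]furan-2(5H)-one F1. Syn hydrozirconation with Cp2Zr(H)Cl (zirconium to the methyl-bearing alkyne carbon) and iodinolysis would give the (8E)-9-iodo tetraene F2. HF·pyridine would free the alcohol to give vinyl iodide F3. Sonogashira coupling of F3 with 7 (Pd(PPh3)4, CuI, i-Pr2NH, THF, 25 °C) then forms the same C(sp)–C(sp2) bond with retention of alkene geometry and gives 35.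

2. Step 11. Syn selectivity of the oxirane opening may erode with the hindered heteroaryl Grignard reagent, giving the wrong allene axis, or the terminal alkyne may be deprotonated instead. The fallback sets out from 12 and 15 and comes back at 19 by delivering hydride, not carbon, in the SN2′ event. Copper-free Sonogashira coupling of 12 with bromide 15 (PdCl2(MeCN)2, XPhos, Cs2CO3, MeCN, 70 °C) would give the furyl alkynyl oxirane (1R,4S,6R)-4-[(tert-butyldimethylsilyl)oxy]-2,2,6-trimethyl-1-{[2-(trimethylsilyl)furan-3-yl]ethynyl}-7-oxabicyclo[4.1.0]heptane F4. Hydrogenolysis with ammonium formate under zerovalent-palladium catalysis (Pd2(dba)3, PBu3, THF, 25 → 40 °C) places palladium, and then hydride, anti to the breaking C–O bond on the furyl-bearing carbon, which should give the same (aS) allenol 19.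

3. Step 17. The silyl triflate may ionise the furfuryl-type allylic ether carbon of the transient silyloxyfuran, causing epimerisation or ring opening at the dihydrofuran C2, and the elimination may give incomplete (Z) control. The fallback sets out from 22 and comes back at 31 without a silyloxyfuran or Lewis acid. Treatment of 22 with CBr4 and excess PPh3 (CH2Cl2, 0 → 25 °C) would give the 5-bromobutenolide F5 and from it the 5-(triphenylphosphonio)butenolide bromide F6. Deprotonation with Et3N in the presence of aldehyde 28 (CH2Cl2, 25 °C) should give 31 by Wittig olefination, the (Z) isomer being the more stable and the one to which a trace of iodine would equilibrate any (E) isomer at this alkyne-free stage.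

Further compounds
F1 | step 20 | (5Z)-3-[(2R,6S,7aR)-6-[(tert-butyldimethylsilyl)oxy]-4,4,7a-trimethyl-2,4,5,6,7,7a-hexahydro-1-benzofuran-2-yl]-5-[(2E,4E,6E)-2-methyldeca-2,4,6-trien-8-yn-1-ylidene]furan-2(5H)-one | CC#C/C=C/C=C/C=C(C)/C=C1/C=C([C@H]2C=C3C(C)(C)C[C@H](O[Si](C)(C)C(C)(C)C)C[C@@]3(C)O2)C(=O)O1
F2 | step 20 | (5Z)-3-[(2R,6S,7aR)-6-[(tert-butyldimethylsilyl)oxy]-4,4,7a-trimethyl-2,4,5,6,7,7a-hexahydro-1-benzofuran-2-yl]-5-[(2E,4E,6E,8E)-9-iodo-2-methyldeca-2,4,6,8-tetraen-1-ylidene]furan-2(5H)-one | I/C(C)=C/C=C/C=C/C=C(C)/C=C1/C=C([C@H]2C=C3C(C)(C)C[C@H](O[Si](C)(C)C(C)(C)C)C[C@@]3(C)O2)C(=O)O1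
F3 | step 20 | (5Z)-3-[(2R,6S,7aR)-6-hydroxy-4,4,7a-trimethyl-2,4,5,6,7,7a-hexahydro-1-benzofuran-2-yl]-5-[(2E,4E,6E,8E)-9-iodo-2-methyldeca-2,4,6,8-tetraen-1-ylidene]furan-2(5H)-one | I/C(C)=C/C=C/C=C/C=C(C)/C=C1/C=C([C@H]2C=C3C(C)(C)C[C@H](O)C[C@@]3(C)O2)C(=O)O1
F4 | step 11 | (1R,4S,6R)-4-[(tert-butyldimethylsilyl)oxy]-2,2,6-trimethyl-1-{[2-(trimethylsilyl)furan-3-yl]ethynyl}-7-oxabicyclo[4.1.0]heptane | C[C@]12O[C@@]1(C#Cc1ccoc1[Si](C)(C)C)C(C)(C)C[C@H](O[Si](C)(C)C(C)(C)C)C2
F5 | step 17 | 5-bromo-3-[(2R,6S,7aR)-6-[(tert-butyldimethylsilyl)oxy]-4,4,7a-trimethyl-2,4,5,6,7,7a-hexahydro-1-benzofuran-2-yl]furan-2(5H)-one | O=C1OC(Br)C=C1[C@H]1C=C2C(C)(C)C[C@H](O[Si](C)(C)C(C)(C)C)C[C@@]2(C)O1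
F6 | step 17 | {4-[(2R,6S,7aR)-6-[(tert-butyldimethylsilyl)oxy]-4,4,7a-trimethyl-2,4,5,6,7,7a-hexahydro-1-benzofuran-2-yl]-5-oxo-2,5-dihydrofuran-2-yl}triphenylphosphonium bromide | [Br-].O=C1OC([P+](c2ccccc2)(c2ccccc2)c2ccccc2)C=C1[C@H]1C=C2C(C)(C)C[C@H](O[Si](C)(C)C(C)(C)C)C[C@@]2(C)O1
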